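Ring A of the target (C1–C5 and C10), with oxygen on C3, the C15 carbon on C4 and the methyl-bearing quaternary C10 para to C3, is treated as a masked 2,4-dimethylphenol. The route rests on one disconnection, the C9–C10 bond. Protonation of a phenolic α-diazoketone lets the para carbon C10 displace dinitrogen from C9, which closes ring B, sets the C10 stereocentre under control of C7 and delivers the ring A 1,4-dien-3-one in one operation. The precursor is a 3-hydroxy-2,6-dimethylbenzyl group (C6) on the (R)-configured C7 of a diazomethyl ketone (C8, C9); C7 carries C11–C13 as a saturated bis(silyloxy)propan-2-yl group, converted into the acrylate only after ring A has been adjusted.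

Key step: step 15

Remark on numbering and configuration: eudesmane numbering is used (ring A C1–C5 and C10, ring B C5–C10, C14 on C10, C15 on C4, C11–C13 on C7; β is the face of C14). The target is read as 3β-acyloxy, 5α-hydroperoxy, 7α-H, 8β-acetoxy, 10β-methyl, that is (3S,5S,7R,8R,10R). TBDPSO = tert-butyldiphenylsilyloxy, TIPSO = triisopropylsilyloxy.

Remark on the precursor: the C7 substituent passes through the key step as CH(CH2OTBDPS)2, not as an alkene. An alkene version would be a 1-(silyloxymethyl)ethenyl (3-silyloxyprop-1-en-2-yl) group, not a 2-substituted vinyl group, because C11 itself is bonded to C7. Such a C11=C13 bond lies β,γ to the diazoketone, where C13 can trap the diazonium carbon C9 in a five-membered ring (acid-promoted cyclopentenone formation); it also makes C7–H allylic as well as α to a carbonyl, and it would not survive the RhCl(PPh3)3 hydrogenation of step 18. The carbon skeleton, the bond formed and the ring closed are unchanged.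

Assumption: diazomethane is used as a preformed ethereal solution.

Step 1
Reactants: 1 2,6-dimethylbenzoic acid
Product: 2 2,6-dimethyl-3-nitrobenzoic acid
Conditions: fuming HNO3, conc. H2SO4, 0 °C to rt
Reagents that add atoms: nitric acid, O[N+](=O)[O-]
Why: Electrophilic aromatic nitration, in which both methyl groups (ortho and para) and the carboxyl group (meta) direct to C3, so one mononitro isomer is expected.

Step 2
Reactants: 2 2,6-dimethyl-3-nitrobenzoic acid
Product: 3 3-amino-2,6-dimethylbenzoic acid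
Conditions: H2 (1 atm), 10% Pd/C, MeOH, rt
Reagents that add atoms: none
Why: Catalytic hydrogenation of an aromatic nitro group to the aniline, with no other reducible group present.

Step 3
Reactants: 3 3-amino-2,6-dimethylbenzoic acid
Product: 5 3-hydroxy-2,6-dimethylbenzoic acid, via arenediazonium hydrogensulfate 4 (not isolated)
Conditions: NaNO2, aq. H2SO4, 0 °C; then dilute H2SO4, 100 °C
Reagents that add atoms: water, O
Why: Diazotisation followed by thermal hydrolysis of the diazonium salt, the standard conversion of an aniline into a phenol.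

Step 4
Reactants: 5 3-hydroxy-2,6-dimethylbenzoic acid
Product: 6 3-(hydroxymethyl)-2,4-dimethylphenol
Conditions: BH3·SMe2, THF, 0 °C to reflux; then MeOH
Reagents that add atoms: none
Why: Borane reduction of a carboxylic acid through its acyloxyborane, which should also work on this 2,6-disubstituted benzoic acid and leaves the phenol untouched.

Step 5
Reactants: 6 3-(hydroxymethyl)-2,4-dimethylphenol
Product: 8 [2,6-dimethyl-3-(TIPSO)phenyl]methanol, via sodium phenoxide 7 (not isolated)
Conditions: NaH (1.0 equiv), THF, 0 °C; then i-Pr3SiCl, 0 °C to rt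
Reagents that add atoms: chlorotri(propan-2-yl)silane, CC(C)[Si](Cl)(C(C)C)C(C)C
Why: Selective O-silylation, since one equivalent of base deprotonates only the phenol (far more acidic than the hindered benzylic alcohol) and the phenoxide takes the silyl chloride.

Step 6
Reactants: 8 [2,6-dimethyl-3-(TIPSO)phenyl]methanol
Product: 9 [3-(bromomethyl)-2,4-dimethylphenoxy]triisopropylsilane
Conditions: PBr3, Et2O, 0 °C
Reagents that add atoms: phosphorus tribromide, BrP(Br)Br
Why: Bromination of a benzylic alcohol through its phosphite ester, mild enough for the aryl silyl ether.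

Step 7
Reactants: 10 diethyl 2-allylmalonate
Product: 11 2-allylpropane-1,3-diol
Conditions: LiAlH4, THF, 0 °C to rt; then H2O, aq. NaOH
Reagents that add atoms: none
Why: Hydride reduction of both ester groups to the symmetrical 1,3-diol, which leaves the isolated alkene alone.

Step 8
Reactants: 11 2-allylpropane-1,3-diol
Product: 12 2-allyl-1,3-bis(TBDPSO)propane
Conditions: t-BuPh2SiCl (2.2 equiv), imidazole, DMF, rt
Reagents that add atoms: tert-butyl(chloro)diphenylsilane, CC(C)(C)[Si](Cl)(c1ccccc1)c1ccccc1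
Why: Imidazole-promoted silylation of two unhindered primary alcohols, which keeps the future C11 free of stereochemistry because both arms are identical.

Step 9
Reactants: 12 2-allyl-1,3-bis(TBDPSO)propane
Product: 13 4-(TBDPSO)-3-[(TBDPSO)methyl]butanoic acid
Conditions: RuCl3·xH2O (cat.), NaIO4, EtOAc/MeCN/H2O, rt
Reagents that add atoms: sodium periodate, [Na+].[O-]I(=O)(=O)=O; water, O
Why: Ruthenium tetroxide-catalysed oxidative cleavage of a terminal alkene to the carboxylic acid with loss of one carbon, under conditions that primary TBDPS ethers tolerate.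

Step 10
Reactants: 13 4-(TBDPSO)-3-[(TBDPSO)methyl]butanoic acid; 14 (R)-4-benzyloxazolidin-2-one
Product: 16 (R)-4-benzyl-3-{4-(TBDPSO)-3-[(TBDPSO)methyl]butanoyl}oxazolidin-2-one, via mixed pivalic anhydride 15 (not isolated)
Conditions: t-BuCOCl, Et3N, THF, −20 °C; then 14, LiCl, −20 °C to rt
Reagents that add atoms: none
Why: N-acylation of the oxazolidinone through a mixed anhydride, in which the pivaloyl carbonyl is shielded so that only the desired acyl group is transferred.

Step 11
Reactants: 16 (R)-4-benzyl-3-{4-(TBDPSO)-3-[(TBDPSO)methyl]butanoyl}oxazolidin-2-one; 9 [3-(bromomethyl)-2,4-dimethylphenoxy]triisopropylsilane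
Product: 18 (R)-4-benzyl-3-[(2R)-4-(TBDPSO)-3-[(TBDPSO)methyl]-2-{[2,6-dimethyl-3-(TIPSO)phenyl]methyl}butanoyl]oxazolidin-2-one, via sodium Z-enolate 17 (not isolated)
Conditions: NaN(SiMe3)2, THF, −78 °C; then 9, −78 to −30 °C
Reagents that add atoms: none
Why: Oxazolidinone-auxiliary (Evans) alkylation, in which the chelated Z-enolate is attacked by the benzylic bromide on the face opposite the auxiliary benzyl group, which sets C7 as (R) and forms the C6–C7 bond.

Step 12
Reactants: 18 (R)-4-benzyl-3-[(2R)-4-(TBDPSO)-3-[(TBDPSO)methyl]-2-{[2,6-dimethyl-3-(TIPSO)phenyl]methyl}butanoyl]oxazolidin-2-one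
Product: 20 (2R)-4-(TBDPSO)-3-[(TBDPSO)methyl]-2-{[2,6-dimethyl-3-(TIPSO)phenyl]methyl}butanoic acid, via lithium peroxycarboxylate 19 (not isolated)
Conditions: LiOH, H2O2, THF/H2O, 0 °C; then Na2SO3; then aq. HCl to pH 3
Reagents that add atoms: hydrogen peroxide, OO
Why: Hydroperoxide-mediated cleavage of the imide at the exocyclic carbonyl, which should release the acid without epimerising C7 and returns the auxiliary.

Step 13
Reactants: 20 (2R)-4-(TBDPSO)-3-[(TBDPSO)methyl]-2-{[2,6-dimethyl-3-(TIPSO)phenyl]methyl}butanoic acid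
Product: 22 (3R)-1-diazo-5-(TBDPSO)-4-[(TBDPSO)methyl]-3-{[2,6-dimethyl-3-(TIPSO)phenyl]methyl}pentan-2-one, via acid chloride 21 (not isolated)
Conditions: 1-chloro-N,N,2-trimethylprop-1-en-1-amine, CH2Cl2, 0 °C; then CH2N2 (excess), Et2O, 0 °C
Reagents that add atoms: diazomethane, C=[N+]=[N-]
Why: Acylation of diazomethane by an acid chloride (first stage of the Arndt–Eistert sequence) introduces C9, and making the chloride under neutral conditions without tertiary amine avoids ketene formation and so protects C7.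

Step 14
Reactants: 22 (3R)-1-diazo-5-(TBDPSO)-4-[(TBDPSO)methyl]-3-{[2,6-dimethyl-3-(TIPSO)phenyl]methyl}pentan-2-one
Product: 23 (3R)-1-diazo-5-(TBDPSO)-4-[(TBDPSO)methyl]-3-[(3-hydroxy-2,6-dimethylphenyl)methyl]pentan-2-one
Conditions: Bu4NF (1.1 equiv), AcOH (1.2 equiv), THF, 0 °C
Reagents that add atoms: none
Why: Fluoride cleavage of a silyl ether, selective because an aryl silyl ether (phenoxide leaving group) should react far faster than the two primary alkyl TBDPS ethers, with acetic acid buffering the phenoxide so that the diazoketone and C7 are not exposed to base.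

Step 15
Reactants: 23 (3R)-1-diazo-5-(TBDPSO)-4-[(TBDPSO)methyl]-3-[(3-hydroxy-2,6-dimethylphenyl)methyl]pentan-2-one
Product: 25 (7R,10S)-12,13-bis(TBDPSO)eudesma-1,4-diene-3,8-dione, via alkanediazonium trifluoroacetate 24 (not isolated)
Conditions: CF3CO2H, CH2Cl2, −20 °C; then aq. NaHCO3
Reagents that add atoms: none
Why: CF3CO2H protonates the diazo carbon C9 to give the α-keto alkanediazonium ion 24, the para carbon C10 of the free phenol displaces dinitrogen from C9 in an intramolecular SN2-type aryl participation, and loss of the phenolic proton from the cyclohexadienyl cation leaves the cross-conjugated 1,4-dien-3-one, so that C14 and C15 stem from the aryl methyl groups and the C3 ketone from the phenol oxygen. The closest known reaction type is the acid-promoted intramolecular para C-alkylation of phenolic diazoketones to cyclohexa-2,5-dienones, including cases in which the para carbon already bears a substituent. Ring B (C5–C6–C7–C8–C9–C10) closes in a 6-exo-tet mode, because the sp3 carbon C9 is attacked and the departing dinitrogen lies outside the ring. The new stereocentre C10 is controlled by C7: ring B forms through a chair-like arrangement with the large C7 side chain equatorial, so C9 bonds to the arene face that places C14 axial and cis to that side chain (10β-methyl, 7α-H). The step needs para (C10) over ortho (C4) C-alkylation and ring closure over capture of C9 by trifluoroacetate; the first should follow from the higher HOMO density para to the hydroxyl and from congestion at C4, which is flanked by the hydroxyl-bearing C3 and the chain-bearing C5, the second from the intramolecular six-membered closure at low temperature in a weakly nucleophilic medium. No other internal nucleophile is present, because the side chain has no alkene and its oxygens are shielded by the t-BuPh2Si groups, and C8 stays a ketone, which removes any 1,3-diaxial contact between a C8 substituent and C14 during closure.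

Step 16
Reactants: 25 (7R,10S)-12,13-bis(TBDPSO)eudesma-1,4-diene-3,8-dione
Product: 26 (8β)-8-hydroxy-12,13-bis(TBDPSO)eudesma-1,4-dien-3-one
Conditions: LiBH(s-Bu)3 (1.1 equiv), THF, −78 °C; then H2O
Reagents that add atoms: none
Why: Reduction with a bulky trialkylborohydride, which should take the saturated C8 ketone in preference to the less electrophilic cross-conjugated dienone and deliver hydride equatorially on the α face because the axial path on the β face is blocked by C14, giving the axial 8β-alcohol (8R).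

Step 17
Reactants: 26 (8β)-8-hydroxy-12,13-bis(TBDPSO)eudesma-1,4-dien-3-one
Product: 27 (8β)-8-acetoxy-12,13-bis(TBDPSO)eudesma-1,4-dien-3-one
Conditions: Ac2O, DMAP, pyridine, CH2Cl2, rt
Reagents that add atoms: acetic anhydride, CC(=O)OC(C)=O
Why: DMAP-catalysed acetylation, which is strong enough for the hindered axial secondary alcohol.

Step 18
Reactants: 27 (8β)-8-acetoxy-12,13-bis(TBDPSO)eudesma-1,4-dien-3-one
Product: 28 (8β)-8-acetoxy-12,13-bis(TBDPSO)eudesm-4-en-3-one
Conditions: H2 (1 atm), RhCl(PPh3)3 (cat.), benzene/EtOH, rt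
Reagents that add atoms: none
Why: Homogeneous hydrogenation with RhCl(PPh3)3 reduces the disubstituted C1=C2 bond and leaves the tetrasubstituted C4=C5 bond, as is established for steroidal and santonin-type 1,4-dien-3-ones.

Step 19
Reactants: 28 (8β)-8-acetoxy-12,13-bis(TBDPSO)eudesm-4-en-3-one
Product: 29 (3β,8β)-8-acetoxy-12,13-bis(TBDPSO)eudesm-4-en-3-ol
Conditions: NaBH4, CeCl3·7H2O, MeOH, −78 to −20 °C
Reagents that add atoms: none
Why: Luche reduction gives 1,2-addition only, and hydride delivery along the axial path on the α face, anti to the axial C14 methyl, should give the equatorial 3β-allylic alcohol (3S).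

Step 20
Reactants: 29 (3β,8β)-8-acetoxy-12,13-bis(TBDPSO)eudesm-4-en-3-ol
Product: 30 (3β,8β)-8-acetoxy-12,13-bis(TBDPSO)eudesm-4-en-3-yl 2-methylpropanoate
Conditions: (i-PrCO)2O, DMAP, Et3N, CH2Cl2, 0 °C to rt
Reagents that add atoms: 2-methylpropanoic anhydride, CC(C)C(=O)OC(=O)C(C)C
Why: DMAP-catalysed acylation of the unhindered equatorial allylic alcohol, with the anhydride chosen so that no chloride is present to attack the allylic position.

Step 21
Reactants: 30 (3β,8β)-8-acetoxy-12,13-bis(TBDPSO)eudesm-4-en-3-yl 2-methylpropanoate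
Product: 31 (3β,8β)-8-acetoxy-12,13-dihydroxyeudesm-4-en-3-yl 2-methylpropanoate
Conditions: HF·pyridine, pyridine, THF, 0 °C to rt
Reagents that add atoms: none
Why: Fluoride desilylation under buffered, non-basic conditions, which should free both primary alcohols without touching or migrating the two esters.

Step 22
Reactants: 31 (3β,8β)-8-acetoxy-12,13-dihydroxyeudesm-4-en-3-yl 2-methylpropanoate
Product: 33 (3β,8β)-8,13-diacetoxy-12-hydroxyeudesm-4-en-3-yl 2-methylpropanoate (both C11 epimers), via cyclic orthoacetate 32 (not isolated)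
Conditions: MeC(OMe)3, PPTS (cat.), CH2Cl2, rt; then H2O, rt
Reagents that add atoms: trimethyl orthoacetate, CC(OC)(OC)OC; water, O
Why: Mono-acylation of a diol through its cyclic orthoester, whose hydrolysis can only give one acetate and so avoids a statistical mixture; the two arms are equivalent, so only C11 epimers arise and both converge in step 23.

Step 23
Reactants: 33 (3β,8β)-8,13-diacetoxy-12-hydroxyeudesm-4-en-3-yl 2-methylpropanoate
Product: 35 (3β,8β)-8-acetoxy-12-oxoeudesma-4,11(13)-dien-3-yl 2-methylpropanoate, via β-acetoxy aldehyde 34 (not isolated)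
Conditions: Dess–Martin periodinane, CH2Cl2, 0 °C to rt; then Et3N, 0 °C
Reagents that add atoms: none
Why: Dess–Martin oxidation of the primary alcohol followed by E1cB loss of acetate from the β-acetoxy aldehyde, which creates the C11=C13 bond, can only eliminate towards C13 and erases the C11 stereocentre.

Step 24
Reactants: 35 (3β,8β)-8-acetoxy-12-oxoeudesma-4,11(13)-dien-3-yl 2-methylpropanoate
Product: 37 methyl (3β,8β)-8-acetoxy-3-(2-methylpropanoyloxy)eudesma-4,11(13)-dien-12-oate, via acrylic acid 36 (not isolated)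
Conditions: NaClO2, NaH2PO4, 2-methylbut-2-ene, t-BuOH/H2O, 0 °C to rt; then MeI, KHCO3, DMF, rt
Reagents that add atoms: sodium chlorite, [Na+].[O-]Cl=O; iodomethane, CI
Why: Pinnick oxidation of the enal, with excess alkene scavenger to keep hypochlorous acid away from C4=C5, followed by O-alkylation of the carboxylate, which avoids dipolar additions to the acrylate.

Step 25
Reactants: 37 methyl (3β,8β)-8-acetoxy-3-(2-methylpropanoyloxy)eudesma-4,11(13)-dien-12-oate
Product: 38 methyl (3β,5α,8β)-8-acetoxy-5-hydroperoxy-3-(2-methylpropanoyloxy)eudesma-4(15),11(13)-dien-12-oate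
Conditions: O2, hν (visible), tetraphenylporphyrin (cat.), CH2Cl2, 0 °C
Reagents that add atoms: dioxygen, O=O
Why: Schenck ene reaction, in which singlet oxygen should bond to C5 on the α face (anti to C14 and to both β-acyloxy groups) and take a hydrogen from the C15 methyl to give the 4(15)-alkene and the 5α-hydroperoxide (5S); the acrylate is too electron-poor to react, and H-3 (geminal to acyloxy) and the equatorial α-hydrogen on C6 are poor donors.

Compound list
1 | 2,6-dimethylbenzoic acid | Cc1cccc(C)c1C(=O)O | starting material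
2 | 2,6-dimethyl-3-nitrobenzoic acid | Cc1ccc([N+](=O)[O-])c(C)c1C(=O)O | intermediate
3 | 3-amino-2,6-dimethylbenzoic acid | Cc1ccc(N)c(C)c1C(=O)O | intermediate
4 | 3-carboxy-2,4-dimethylbenzenediazonium hydrogensulfate | Cc1ccc([N+]#N)c(C)c1C(=O)O.OS(=O)(=O)[O-] | intermediate
5 | 3-hydroxy-2,6-dimethylbenzoic acid | Cc1ccc(O)c(C)c1C(=O)O | intermediate
6 | 3-(hydroxymethyl)-2,4-dimethylphenol | Cc1ccc(O)c(C)c1CO | intermediate
7 | sodium 3-(hydroxymethyl)-2,4-dimethylphenoxide | Cc1ccc([O-])c(C)c1CO.[Na+] | intermediate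
8 | [2,6-dimethyl-3-(triisopropylsilyloxy)phenyl]methanol | Cc1ccc(O[Si](C(C)C)(C(C)C)C(C)C)c(C)c1CO | intermediate
9 | [3-(bromomethyl)-2,4-dimethylphenoxy]triisopropylsilane | Cc1ccc(O[Si](C(C)C)(C(C)C)C(C)C)c(C)c1CBr | intermediate
10 | diethyl 2-allylmalonate | C=CCC(C(=O)OCC)C(=O)OCC | starting material
11 | 2-allylpropane-1,3-diol | C=CCC(CO)CO | intermediate
12 | 2-allyl-1,3-bis(tert-butyldiphenylsilyloxy)propane | C=CCC(CO[Si](c1ccccc1)(c1ccccc1)C(C)(C)C)CO[Si](c1ccccc1)(c1ccccc1)C(C)(C)C | intermediate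
13 | 4-(tert-butyldiphenylsilyloxy)-3-[(tert-butyldiphenylsilyloxy)methyl]butanoic acid | OC(=O)CC(CO[Si](c1ccccc1)(c1ccccc1)C(C)(C)C)CO[Si](c1ccccc1)(c1ccccc1)C(C)(C)C | intermediate
14 | (R)-4-benzyloxazolidin-2-one | O=C1N[C@H](Cc2ccccc2)CO1 | starting material
15 | mixed anhydride of 13 with pivalic acid | CC(C)(C)C(=O)OC(=O)CC(CO[Si](c1ccccc1)(c1ccccc1)C(C)(C)C)CO[Si](c1ccccc1)(c1ccccc1)C(C)(C)C | intermediate
16 | (R)-4-benzyl-3-{4-(TBDPSO)-3-[(TBDPSO)methyl]butanoyl}oxazolidin-2-one | O=C1OC[C@@H](Cc2ccccc2)N1C(=O)CC(CO[Si](c1ccccc1)(c1ccccc1)C(C)(C)C)CO[Si](c1ccccc1)(c1ccccc1)C(C)(C)C | intermediate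
17 | sodium (Z)-enolate of 16 | [Na+].[O-]/C(=C\C(CO[Si](c1ccccc1)(c1ccccc1)C(C)(C)C)CO[Si](c1ccccc1)(c1ccccc1)C(C)(C)C)N1[C@H](Cc2ccccc2)COC1=O | intermediate
18 | (R)-4-benzyl-3-[(2R)-4-(TBDPSO)-3-[(TBDPSO)methyl]-2-{[2,6-dimethyl-3-(TIPSO)phenyl]methyl}butanoyl]oxazolidin-2-one | O=C1OC[C@@H](Cc2ccccc2)N1C(=O)[C@H](Cc1c(C)c(O[Si](C(C)C)(C(C)C)C(C)C)ccc1C)C(CO[Si](c1ccccc1)(c1ccccc1)C(C)(C)C)CO[Si](c1ccccc1)(c1ccccc1)C(C)(C)C | intermediate
19 | lithium peroxycarboxylate of 20 | [Li+].[O-]OC(=O)[C@H](Cc1c(C)c(O[Si](C(C)C)(C(C)C)C(C)C)ccc1C)C(CO[Si](c1ccccc1)(c1ccccc1)C(C)(C)C)CO[Si](c1ccccc1)(c1ccccc1)C(C)(C)C | intermediate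
20 | (2R)-4-(TBDPSO)-3-[(TBDPSO)methyl]-2-{[2,6-dimethyl-3-(TIPSO)phenyl]methyl}butanoic acid | OC(=O)[C@H](Cc1c(C)c(O[Si](C(C)C)(C(C)C)C(C)C)ccc1C)C(CO[Si](c1ccccc1)(c1ccccc1)C(C)(C)C)CO[Si](c1ccccc1)(c1ccccc1)C(C)(C)C | intermediate
21 | acid chloride of 20 | ClC(=O)[C@H](Cc1c(C)c(O[Si](C(C)C)(C(C)C)C(C)C)ccc1C)C(CO[Si](c1ccccc1)(c1ccccc1)C(C)(C)C)CO[Si](c1ccccc1)(c1ccccc1)C(C)(C)C | intermediate
22 | (3R)-1-diazo-5-(TBDPSO)-4-[(TBDPSO)methyl]-3-{[2,6-dimethyl-3-(TIPSO)phenyl]methyl}pentan-2-one | [N-]=[N+]=CC(=O)[C@H](Cc1c(C)c(O[Si](C(C)C)(C(C)C)C(C)C)ccc1C)C(CO[Si](c1ccccc1)(c1ccccc1)C(C)(C)C)CO[Si](c1ccccc1)(c1ccccc1)C(C)(C)C | intermediate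
23 | (3R)-1-diazo-5-(TBDPSO)-4-[(TBDPSO)methyl]-3-[(3-hydroxy-2,6-dimethylphenyl)methyl]pentan-2-one (key-step precursor) | [N-]=[N+]=CC(=O)[C@H](Cc1c(C)c(O)ccc1C)C(CO[Si](c1ccccc1)(c1ccccc1)C(C)(C)C)CO[Si](c1ccccc1)(c1ccccc1)C(C)(C)C | intermediate
24 | (3R)-5-(TBDPSO)-4-[(TBDPSO)methyl]-3-[(3-hydroxy-2,6-dimethylphenyl)methyl]-2-oxopentane-1-diazonium trifluoroacetate | N#[N+]CC(=O)[C@H](Cc1c(C)c(O)ccc1C)C(CO[Si](c1ccccc1)(c1ccccc1)C(C)(C)C)CO[Si](c1ccccc1)(c1ccccc1)C(C)(C)C.[O-]C(=O)C(F)(F)F | intermediate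
25 | (7R,10S)-12,13-bis(TBDPSO)eudesma-1,4-diene-3,8-dione (7α-H, 10β-methyl; key-step product) | CC(C)(C)[Si](c1ccccc1)(c1ccccc1)OCC(CO[Si](c1ccccc1)(c1ccccc1)C(C)(C)C)[C@H]1CC2=C(C)C(=O)C=C[C@]2(C)CC1=O | intermediate
26 | (8β)-8-hydroxy-12,13-bis(TBDPSO)eudesma-1,4-dien-3-one | CC(C)(C)[Si](c1ccccc1)(c1ccccc1)OCC(CO[Si](c1ccccc1)(c1ccccc1)C(C)(C)C)[C@H]1CC2=C(C)C(=O)C=C[C@]2(C)C[C@H]1O | intermediate
27 | (8β)-8-acetoxy-12,13-bis(TBDPSO)eudesma-1,4-dien-3-one | CC(C)(C)[Si](c1ccccc1)(c1ccccc1)OCC(CO[Si](c1ccccc1)(c1ccccc1)C(C)(C)C)[C@H]1CC2=C(C)C(=O)C=C[C@]2(C)C[C@H]1OC(C)=O | intermediate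
28 | (8β)-8-acetoxy-12,13-bis(TBDPSO)eudesm-4-en-3-one | CC(C)(C)[Si](c1ccccc1)(c1ccccc1)OCC(CO[Si](c1ccccc1)(c1ccccc1)C(C)(C)C)[C@H]1CC2=C(C)C(=O)CC[C@]2(C)C[C@H]1OC(C)=O | intermediate
29 | (3β,8β)-8-acetoxy-12,13-bis(TBDPSO)eudesm-4-en-3-ol | CC(C)(C)[Si](c1ccccc1)(c1ccccc1)OCC(CO[Si](c1ccccc1)(c1ccccc1)C(C)(C)C)[C@H]1CC2=C(C)[C@@H](O)CC[C@]2(C)C[C@H]1OC(C)=O | intermediate
30 | (3β,8β)-8-acetoxy-12,13-bis(TBDPSO)eudesm-4-en-3-yl 2-methylpropanoate | CC(C)(C)[Si](c1ccccc1)(c1ccccc1)OCC(CO[Si](c1ccccc1)(c1ccccc1)C(C)(C)C)[C@H]1CC2=C(C)[C@@H](OC(=O)C(C)C)CC[C@]2(C)C[C@H]1OC(C)=O | intermediate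
31 | (3β,8β)-8-acetoxy-12,13-dihydroxyeudesm-4-en-3-yl 2-methylpropanoate | OCC(CO)[C@H]1CC2=C(C)[C@@H](OC(=O)C(C)C)CC[C@]2(C)C[C@H]1OC(C)=O | intermediate
32 | cyclic orthoacetate of 31 (2-methoxy-2-methyl-1,3-dioxan-5-yl group on C7, either configuration at the orthoester carbon) | COC1(C)OCC(CO1)[C@H]1CC2=C(C)[C@@H](OC(=O)C(C)C)CC[C@]2(C)C[C@H]1OC(C)=O | intermediate
33 | (3β,8β)-8,13-diacetoxy-12-hydroxyeudesm-4-en-3-yl 2-methylpropanoate (both C11 epimers) | CC(=O)OCC(CO)[C@H]1CC2=C(C)[C@@H](OC(=O)C(C)C)CC[C@]2(C)C[C@H]1OC(C)=O | intermediate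
34 | (3β,8β)-8,13-diacetoxy-12-oxoeudesm-4-en-3-yl 2-methylpropanoate (both C11 epimers) | CC(=O)OCC(C=O)[C@H]1CC2=C(C)[C@@H](OC(=O)C(C)C)CC[C@]2(C)C[C@H]1OC(C)=O | intermediate
35 | (3β,8β)-8-acetoxy-12-oxoeudesma-4,11(13)-dien-3-yl 2-methylpropanoate | C=C(C=O)[C@H]1CC2=C(C)[C@@H](OC(=O)C(C)C)CC[C@]2(C)C[C@H]1OC(C)=O | intermediate
36 | (3β,8β)-8-acetoxy-3-(2-methylpropanoyloxy)eudesma-4,11(13)-dien-12-oic acid | C=C(C(=O)O)[C@H]1CC2=C(C)[C@@H](OC(=O)C(C)C)CC[C@]2(C)C[C@H]1OC(C)=O | intermediate
37 | methyl (3β,8β)-8-acetoxy-3-(2-methylpropanoyloxy)eudesma-4,11(13)-dien-12-oate | C=C(C(=O)OC)[C@H]1CC2=C(C)[C@@H](OC(=O)C(C)C)CC[C@]2(C)C[C@H]1OC(C)=O | intermediate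
38 | methyl (3β,5α,8β)-8-acetoxy-5-hydroperoxy-3-(2-methylpropanoyloxy)eudesma-4(15),11(13)-dien-12-oate, (3S,5S,7R,8R,10R), CNP0244758.1 | C=C(C(=O)OC)[C@H]1C[C@@]2(OO)C(=C)[C@@H](OC(=O)C(C)C)CC[C@]2(C)C[C@H]1OC(C)=O | target

Total step count: 25 (steps 1–6 make the benzylic bromide, steps 7–10 the acyl oxazolidinone, steps 11–25 the main line).
Longest linear sequence: 21 steps (steps 1–6, then 11–25).

Steps most likely to fail

Step 15. The diazonium ion may be intercepted by trifluoroacetate, attack at the ortho carbon C4 may compete with attack at C10, or the two arene faces may be poorly differentiated. The fallback makes the same C9–C10 bond by anionic phenoxide alkylation instead of diazonium capture. Setting out from 23, aqueous HBr in Et2O at 0 °C should convert the diazoketone into the bromomethyl ketone (3R)-1-bromo-5-(TBDPSO)-4-[(TBDPSO)methyl]-3-[(3-hydroxy-2,6-dimethylphenyl)methyl]pentan-2-one F1. One equivalent of KOt-Bu in t-BuOH/THF at rt then deprotonates only the phenol, and the para carbon of the phenoxide displaces bromide from C9; the base is limited to one equivalent to spare C7. The route is rejoined at 25.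

Step 25. Oxygen may be delivered to C4 with hydrogen abstraction from C6, H-3 may be abstracted, attack may occur on the β face, or the ene reaction may be slow because the allylic ester deactivates the alkene. The fallback builds the C5–O bond by epoxidation and then exchanges oxygen for the hydroperoxide. Setting out from 37, 3-chloroperoxybenzoic acid (NaHCO3, CH2Cl2, 0 °C) should epoxidise the electron-rich C4=C5 bond on the α face and leave the acrylate, giving the epoxide methyl (3β,4α,5α,8β)-8-acetoxy-4,5-epoxy-3-(2-methylpropanoyloxy)eudesm-11(13)-en-12-oate F2. Base-induced isomerisation of the epoxide with diethylaluminium 2,2,6,6-tetramethylpiperidide (toluene, 0 °C), which removes a proton from C15, should give the tertiary allylic alcohol methyl (3β,5α,8β)-8-acetoxy-5-hydroxy-3-(2-methylpropanoyloxy)eudesma-4(15),11(13)-dien-12-oate F3. Acid-catalysed exchange of the tertiary allylic hydroxyl with H2O2 (50% H2O2, cat. H2SO4, Et2O, 0 °C), through the allyl cation trapped at C5 on the face anti to C14, returns to 38.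

Step 16. Hydride may add to the ring A dienone, or the two faces of C8 may not be discriminated well enough. The fallback removes the need to distinguish the two carbonyl groups at this stage and separates the two oxygens later by acylation rate. Setting out from 25, hydrogenation of C1=C2 (H2, RhCl(PPh3)3, benzene/EtOH) should give the ene-dione 12,13-bis(TBDPSO)eudesm-4-ene-3,8-dione F4. Reduction of both carbonyl groups (NaBH4, CeCl3·7H2O, MeOH, −78 °C), each anti to C14 in the sense described for steps 16 and 19, should give the diol (3β,8β)-12,13-bis(TBDPSO)eudesm-4-ene-3,8-diol F5. One equivalent of 2-methylpropanoic anhydride (DMAP cat., Et3N, CH2Cl2, −20 °C) should acylate the unhindered equatorial allylic 3β-hydroxyl first and give (3β,8β)-8-hydroxy-12,13-bis(TBDPSO)eudesm-4-en-3-yl 2-methylpropanoate F6. Acetylation of the hindered axial 8β-hydroxyl (Ac2O, DMAP, pyridine) rejoins the route at 30.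

Further compounds
F1 | step 15 | (3R)-1-bromo-5-(TBDPSO)-4-[(TBDPSO)methyl]-3-[(3-hydroxy-2,6-dimethylphenyl)methyl]pentan-2-one | BrCC(=O)[C@H](Cc1c(C)c(O)ccc1C)C(CO[Si](c1ccccc1)(c1ccccc1)C(C)(C)C)CO[Si](c1ccccc1)(c1ccccc1)C(C)(C)C
F2 | step 25 | methyl (3β,4α,5α,8β)-8-acetoxy-4,5-epoxy-3-(2-methylpropanoyloxy)eudesm-11(13)-en-12-oate | C=C(C(=O)OC)[C@H]1C[C@@]2(O3)[C@@]3(C)[C@@H](OC(=O)C(C)C)CC[C@]2(C)C[C@H]1OC(C)=O
F3 | step 25 | methyl (3β,5α,8β)-8-acetoxy-5-hydroxy-3-(2-methylpropanoyloxy)eudesma-4(15),11(13)-dien-12-oate | C=C(C(=O)OC)[C@H]1C[C@@]2(O)C(=C)[C@@H](OC(=O)C(C)C)CC[C@]2(C)C[C@H]1OC(C)=O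
F4 | step 16 | 12,13-bis(TBDPSO)eudesm-4-ene-3,8-dione (7α-H, 10β-methyl) | CC(C)(C)[Si](c1ccccc1)(c1ccccc1)OCC(CO[Si](c1ccccc1)(c1ccccc1)C(C)(C)C)[C@H]1CC2=C(C)C(=O)CC[C@]2(C)CC1=O
F5 | step 16 | (3β,8β)-12,13-bis(TBDPSO)eudesm-4-ene-3,8-diol | CC(C)(C)[Si](c1ccccc1)(c1ccccc1)OCC(CO[Si](c1ccccc1)(c1ccccc1)C(C)(C)C)[C@H]1CC2=C(C)[C@@H](O)CC[C@]2(C)C[C@H]1O
F6 | step 16 | (3β,8β)-8-hydroxy-12,13-bis(TBDPSO)eudesm-4-en-3-yl 2-methylpropanoate | CC(C)(C)[Si](c1ccccc1)(c1ccccc1)OCC(CO[Si](c1ccccc1)(c1ccccc1)C(C)(C)C)[C@H]1CC2=C(C)[C@@H](OC(=O)C(C)C)CC[C@]2(C)C[C@H]1O
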